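(The data stem from a simulated flask for an exercise; scatter was added.)

At 4.7 h you have a reading in each of the oak, alder and elm runs, and that is also the time asked of the birch run, so what you want is the share of the charge that has become product by then.

| flask | starting material | time |
|---|---|---|
| oak | 0.100 M |  |
| alder | 0.0600 M |  |
| elm | 0.150 M |  |
| birch | 0.210 M | 4.7 h |

| run | time / h | [product] / M |
|---|---|---|
| oak run | 0.27 | 0.0054 |
| oak run | 0.81 | 0.0182 |
| oak run | 1.6 | 0.0300 |
| oak run | 2.5 | 0.0370 |
| oak run | 3.5 | 0.0381 |
| oak run | 4.7 | 0.0404 |
| alder run | 0.27 | 0.0051 |
| alder run | 0.81 | 0.0137 |
| alder run | 1.6 | 0.0178 |
| alder run | 2.5 | 0.0212 |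
| alder run | 3.5 | 0.0232 |
| alder run | 4.7 | 0.0235 |
| elm run | 0.27 | 0.0104 |
| elm run | 0.81 | 0.0299 |
| elm run | 1.6 | 0.0444 |
| elm run | 2.5 | 0.0549 |
| elm run | 3.5 | 0.0594 |
| elm run | 4.7 | 0.0621 |

(readings scatter by 0.001 M)

- Overall: starting material -> product.
- Constant volume, constant temperature.
- An order is taken over about fifteen percent of the charge, up and down.

- apparent order in [starting material] of the starting rate, round the charge of the oak run (the rate where two percent of its starting material have turned into product) (one fixed amount of product, the same in the runs compared)
- product in the birch run at 4.7 h, as a share of the starting material charged
- which of these the readings show (the substrate is lost by itself / the substrate pairs with itself / nothing beyond the main steps / two substrates go astray together)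

My first estimate takes each run alone: 39.2% in alder, 40.4% in oak, 41.4% in elm. The large number is therefore a share near 40.4% of the charge, and the correction that birch might need is the climb of 2.2 percentage points from alder to elm. One reading's scatter is already 1.67% of the alder charge, so I apply no correction. These shares do not fall as the charge rises from 0.0600 M in alder to 0.150 M in elm, whereas a loss taking starting material in pairs takes a growing share of a larger charge, so I take the starting material to be lost by itself, alongside its turning into product. Product at 1.6 h, before the curves level off, gives the order as a reading: the elm-to-alder ratio of products against the ratio of charges has the exponent 0.998.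

The weak link is leaning on single runs, so I reforge it by pooling. Define f, the yield at that time, as the summed last readings over the summed charges: 40.6%, with a scatter of 0.559%. For birch that makes 0.0854 M of product.

The forecast gives order 0.9 (0.72 to 1.08), a share of 41% (39% to 43%) and "the substrate is lost by itself", on the ground that “All three runs level off at about the same share of the charge”; its order lies below mine and its share above mine.

The birch run gives 41.2% at 4.7 h, the order of the starting rate round the oak charge comes to 1.0, and the readings show that the substrate is lost by itself.

    starting material → product (0.3190 /h)
    starting material → decomposed substrate (0.4320 /h)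

That is 0.0866 M of product in the birch run, against the 0.0854 M that f gave. The time for a quarter of the charge to become product is 1.18 h in oak, 1.18 h in alder and 1.18 h in elm. Put f to the alder run: it gives 0.0244 M at 4.7 h, and the 0.0150 M that makes a quarter of the alder charge stands at 1.18 h.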